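The two 4-aryl-chroman-2-ones are joined at C3–C3′, and everything rests on forming the C3–C4 bond of the 5,7-dioxygenated half (unprimed: ring A benzo, ring B 4-aryl, ring C lactone) by carbene C–H insertion. The step exploits C4, a doubly benzylic carbon between rings A and B whose C–H bond lies six atoms from C3 (C3, C2, O1, C8a, C4a, C4). A rhodium carbene at C3, tied by an ester to the ring A phenol oxygen and bearing the intact 4′-aryl coumarin of the primed half, inserts into one enantiotopic C4–H bond, closing ring C and fixing C4 in one operation. The precursor is the ring A aryl ester of a coumarin-3-yl diazoacetate.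

Key step: step 9

Remarks on the chemistry (chroman-2-one numbering; primed locants and rings A′, B′, C′ for the 5,6,7,8-tetraoxygenated half):
- The target is (3S,4R,3′S,4′R), which means 3,4-cis in both lactones.
- Assumption: the sense of induction of a chiral dirhodium carboxylate in this ring closure cannot be predicted. Rh2(S-PTAD)4 is written; its R antipode is used instead if that is the one leading to 4R.
- Blocking groups: C8 of ring A carries a hydrogen and, like C4a, sits five atoms from the carbene carbon, so electrophilic attack there would close a benzofuranone. C8 and C6 are therefore blocked with bromine, which falls off in the hydrogenation step at no extra cost.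
- Choice of C3 epimer for the hydrogenation: allylic 1,3-strain should hold C3–H in the coumarin plane and put the C4 branch over one coumarin face. Addition anti to C4 then leads to 4′R only from the 3R (3,4-trans) epimer. The route therefore hydrogenates the trans epimer and sets C3 and C3′ afterwards by kinetic protonation.
- Choice of reductant: C3–H of the insertion product is acidic (lactone carbonyl plus coumarin), so basic hydride reagents are avoided in favour of catalytic hydrogenation.

Step 1
Reactants: 1 1,2,3,4-tetramethoxybenzene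
Product: 4 2,3,4,5-tetramethoxyphenol, via aryllithium 2 (not isolated), via lithium aryltrimethoxyborate 3 (not isolated)
Conditions: n-BuLi, TMEDA, THF, 0 °C; B(OMe)3, −78 °C → rt; AcOH, 30% H2O2, 0 °C → rt
Reagents that add atoms: hydrogen peroxide, OO
Why: Directed ortho-lithiation next to a methoxy group (the two ring hydrogens are equivalent), borylation and oxidative C–B to C–O conversion form a standard one-flask phenol synthesis.

Step 2
Reactants: 4 2,3,4,5-tetramethoxyphenol; 5 4-methoxybenzoyl chloride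
Product: 6 (2-hydroxy-3,4,5,6-tetramethoxyphenyl)(4-methoxyphenyl)methanone
Conditions: TiCl4, CH2Cl2, 0 °C → reflux; 1 M HCl
Reagents that add atoms: none
Why: Friedel–Crafts acylation through the titanium phenoxide (O-acylated material converging by Fries rearrangement) can only reach the single free ring position, which lies ortho to the hydroxyl.

Step 3
Reactants: 6 (2-hydroxy-3,4,5,6-tetramethoxyphenyl)(4-methoxyphenyl)methanone; 7 methyl 4-chloro-4-oxobutanoate
Product: 9 methyl 2-[5,6,7,8-tetramethoxy-4-(4-methoxyphenyl)-2-oxo-2H-chromen-3-yl]acetate, via aryl methyl succinate 8 (not isolated)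
Conditions: Et3N, DMAP (cat.), CH2Cl2, 0 °C → rt; then DBU, MeCN, 80 °C
Reagents that add atoms: none
Why: O-acylation followed by base-mediated intramolecular aldol condensation of the aryl ester enolate onto the neighbouring, non-enolisable diaryl ketone (Kostanecki-type coumarin synthesis) closes the six-membered lactone and dehydrates into conjugation.

Step 4
Reactants: 9 methyl 2-[5,6,7,8-tetramethoxy-4-(4-methoxyphenyl)-2-oxo-2H-chromen-3-yl]acetate
Product: 10 2-[5,6,7,8-tetramethoxy-4-(4-methoxyphenyl)-2-oxo-2H-chromen-3-yl]acetic acid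
Conditions: LiOH, THF/H2O, rt; then 1 M HCl
Reagents that add atoms: lithium hydroxide, [Li+].[OH-]
Why: Saponification of the methyl ester; if hydroxide also opens the coumarin, the Z-configured tetrasubstituted cinnamate recloses on acidification.

Step 5
Reactants: 11 2-hydroxy-4,6-dimethoxybenzaldehyde; 12 4-methoxyphenylmagnesium bromide
Product: 14 2-(4-methoxybenzyl)-3,5-dimethoxyphenol, via benzhydrol 13 (not isolated)
Conditions: 12 (2.3 equiv), THF, 0 °C → rt; 1 M HCl; then Et3SiH, CF3CO2H, CH2Cl2, 0 °C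
Reagents that add atoms: none
Why: Grignard addition to the aldehyde (the first equivalent only deprotonates the phenol) places the benzyl carbon ortho to the hydroxyl without a regiochemical question, and ionic hydrogenation of the doubly donor-stabilised benzhydryl cation removes the carbinol oxygen.

Step 6
Reactants: 14 2-(4-methoxybenzyl)-3,5-dimethoxyphenol
Product: 15 2,4-dibromo-3,5-dimethoxy-6-(4-methoxybenzyl)phenol
Conditions: NBS (2.05 equiv), MeCN, −20 → 0 °C, dark
Reagents that add atoms: N-bromosuccinimide, O=C1CCC(=O)N1Br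
Why: Electrophilic aromatic bromination goes to the two free positions of the trioxygenated ring, which is far more nucleophilic than the anisyl ring, and so blocks the future C8 and C6 against carbene attack.

Step 7
Reactants: 10 2-[5,6,7,8-tetramethoxy-4-(4-methoxyphenyl)-2-oxo-2H-chromen-3-yl]acetic acid; 15 2,4-dibromo-3,5-dimethoxy-6-(4-methoxybenzyl)phenol
Product: 16 2,4-dibromo-3,5-dimethoxy-6-(4-methoxybenzyl)phenyl 2-[5,6,7,8-tetramethoxy-4-(4-methoxyphenyl)-2-oxo-2H-chromen-3-yl]acetate
Conditions: DCC, DMAP (cat.), CH2Cl2, 0 °C → rt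
Reagents that add atoms: none
Why: Steglich esterification, in which the DMAP-activated acid acylates the acidic dibromophenol.

Step 8
Reactants: 16 2,4-dibromo-3,5-dimethoxy-6-(4-methoxybenzyl)phenyl 2-[5,6,7,8-tetramethoxy-4-(4-methoxyphenyl)-2-oxo-2H-chromen-3-yl]acetate
Product: 17 2,4-dibromo-3,5-dimethoxy-6-(4-methoxybenzyl)phenyl 2-diazo-2-[5,6,7,8-tetramethoxy-4-(4-methoxyphenyl)-2-oxo-2H-chromen-3-yl]acetate
Conditions: p-ABSA, DBU, MeCN, 0 °C → rt
Reagents that add atoms: 4-acetamidobenzenesulfonyl azide, CC(=O)Nc1ccc(cc1)S(=O)(=O)N=[N+]=[N-]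
Why: Regitz diazo transfer to a methylene group activated by the aryl ester carbonyl and the coumarin C3′ position, as for arylacetates.

Step 9
Reactants: 17 2,4-dibromo-3,5-dimethoxy-6-(4-methoxybenzyl)phenyl 2-diazo-2-[5,6,7,8-tetramethoxy-4-(4-methoxyphenyl)-2-oxo-2H-chromen-3-yl]acetate
Product: 18 (3S,4R)-6,8-dibromo-5,7-dimethoxy-4-(4-methoxyphenyl)-3-[5,6,7,8-tetramethoxy-4-(4-methoxyphenyl)-2-oxo-2H-chromen-3-yl]chroman-2-one (3,4-cis)
Conditions: Rh2(S-PTAD)4 (tetrakis[(S)-N-phthaloyl-(1-adamantyl)glycinato]dirhodium, 1 mol %), CH2Cl2, 4 Å molecular sieves, 40 °C, slow addition of 17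
Reagents that add atoms: none
Why: Proposed new method: loss of N2 gives a rhodium carbene at C3 that is conjugated with the coumarin C3′=C4′ bond and flanked by the aryl ester; in the s-cis ester rotamer its vacant orbital reaches the C4–H bond, and hydride-like transfer from C4 with simultaneous C3–C4 bond formation in a three-centre transition state gives the lactone, the closest known reaction type being the intramolecular benzylic C–H insertion of donor/acceptor rhodium carbenes from aryl- and vinyldiazoacetates that delivers dihydrobenzofurans and small lactones. Ring C closes as a six-membered lactone by 1,6-insertion (C3, C2, O1, C8a, C4a, C4) through a six-membered cyclic transition state, and the carbene cannot be diverted by a hydride shift because C3′ is trigonal and bears no hydrogen. C4 is controlled by the chiral phthalimido-carboxylate ligands, which choose one of the two enantiotopic hydrogens of the CH2 group; C3 is fixed in the same transition state by the approach geometry (cis expected by analogy with cis-selective insertions of this carbene class) and is not critical, since it is re-set in steps 10 and 11. The step needs site selectivity for C4–H over electrophilic attack on arene carbons: C8 and C6 are blocked by bromine, the ortho carbons of ring B′ are protected because the peri 5′-methoxy group holds that ring perpendicular to the coumarin, and methyl ethers offer no activated C–H bond, whereas C4–H is doubly benzylic and flanked by two donor arenes.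

Step 10
Reactants: 18 (3S,4R)-6,8-dibromo-5,7-dimethoxy-4-(4-methoxyphenyl)-3-[5,6,7,8-tetramethoxy-4-(4-methoxyphenyl)-2-oxo-2H-chromen-3-yl]chroman-2-one (3,4-cis)
Product: 21 (3R,4R)-5,7-dimethoxy-4-(4-methoxyphenyl)-3-[(3S,4R)-5,6,7,8-tetramethoxy-4-(4-methoxyphenyl)-2-oxochroman-3-yl]chroman-2-one, via 3,4-trans dibromide 19 (not isolated), via 3,4-trans coumarin 20 (not isolated)
Conditions: DBU (0.2 equiv), EtOAc, rt; then Et3N (3 equiv), 10% Pd/C, H2 (50 bar), 50 °C
Reagents that add atoms: none
Why: DBU equilibrates the acidic C3 centre to the more stable 3,4-trans lactone, in which allylic 1,3-strain keeps C3–H in the coumarin plane and puts the bulky C4 branch over one face; hydrogenolysis of both C–Br bonds and syn hydrogenation of C3′=C4′ on the face opposite C4 then set C4′ as R (substrate-controlled heterogeneous hydrogenation), while C3 and C3′ are left for step 11.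

Step 11
Reactants: 21 (3R,4R)-5,7-dimethoxy-4-(4-methoxyphenyl)-3-[(3S,4R)-5,6,7,8-tetramethoxy-4-(4-methoxyphenyl)-2-oxochroman-3-yl]chroman-2-one
Product: 23 (3S,4R)-5,7-dimethoxy-4-(4-methoxyphenyl)-3-[(3S,4R)-5,6,7,8-tetramethoxy-4-(4-methoxyphenyl)-2-oxochroman-3-yl]chroman-2-one, via dilithium bis-enolate 22 (not isolated)
Conditions: LiN(i-Pr)2 (3 equiv), THF, −78 °C; then AcOH in THF, −78 °C
Reagents that add atoms: none
Why: Double deprotonation gives the bis-enolate, which erases C3 and C3′, and kinetic protonation of each enolate carbon on the face away from the pseudo-axial aryl group at C4 or C4′ should give the 3,4-cis arrangement in both lactones (kinetic enolate protonation, contra-thermodynamic).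

Step 12
Reactants: 23 (3S,4R)-5,7-dimethoxy-4-(4-methoxyphenyl)-3-[(3S,4R)-5,6,7,8-tetramethoxy-4-(4-methoxyphenyl)-2-oxochroman-3-yl]chroman-2-one
Product: 24 (3S,4R)-5,7-dihydroxy-4-(4-hydroxyphenyl)-3-[(3S,4R)-5,6,7,8-tetrahydroxy-4-(4-hydroxyphenyl)-2-oxochroman-3-yl]chroman-2-one
Conditions: BBr3 (20 equiv), CH2Cl2, −78 °C → rt, argon; then degassed ice water
Reagents that add atoms: none
Why: Lewis acid-mediated cleavage of all eight aryl methyl ethers under non-basic conditions that leave the C3 and C3′ centres alone; rings A and A′ are symmetric about their C4a–C7 axes, so a transient lactone opening can only reclose to the same compound.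

Compound list
1 | 1,2,3,4-tetramethoxybenzene | COc1ccc(OC)c(OC)c1OC | starting material
2 | (2,3,4,5-tetramethoxyphenyl)lithium | [Li]c1cc(OC)c(OC)c(OC)c1OC | intermediate
3 | lithium trimethoxy(2,3,4,5-tetramethoxyphenyl)borate | [Li+].CO[B-](OC)(OC)c1cc(OC)c(OC)c(OC)c1OC | intermediate
4 | 2,3,4,5-tetramethoxyphenol | COc1cc(O)c(OC)c(OC)c1OC | intermediate
5 | 4-methoxybenzoyl chloride | COc1ccc(cc1)C(Cl)=O | starting material
6 | (2-hydroxy-3,4,5,6-tetramethoxyphenyl)(4-methoxyphenyl)methanone | COc1ccc(cc1)C(=O)c1c(O)c(OC)c(OC)c(OC)c1OC | intermediate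
7 | methyl 4-chloro-4-oxobutanoate | COC(=O)CCC(Cl)=O | starting material
8 | 2-(4-methoxybenzoyl)-3,4,5,6-tetramethoxyphenyl methyl butanedioate | COC(=O)CCC(=O)Oc1c(OC)c(OC)c(OC)c(OC)c1C(=O)c1ccc(OC)cc1 | intermediate
9 | methyl 2-[5,6,7,8-tetramethoxy-4-(4-methoxyphenyl)-2-oxo-2H-chromen-3-yl]acetate | COC(=O)Cc1c(-c2ccc(OC)cc2)c2c(OC)c(OC)c(OC)c(OC)c2oc1=O | intermediate
10 | 2-[5,6,7,8-tetramethoxy-4-(4-methoxyphenyl)-2-oxo-2H-chromen-3-yl]acetic acid | OC(=O)Cc1c(-c2ccc(OC)cc2)c2c(OC)c(OC)c(OC)c(OC)c2oc1=O | intermediate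
11 | 2-hydroxy-4,6-dimethoxybenzaldehyde | COc1cc(O)c(C=O)c(OC)c1 | starting material
12 | 4-methoxyphenylmagnesium bromide | COc1ccc([Mg]Br)cc1 | starting material
13 | 2-[hydroxy(4-methoxyphenyl)methyl]-3,5-dimethoxyphenol (racemic) | COc1ccc(cc1)C(O)c1c(O)cc(OC)cc1OC | intermediate
14 | 2-(4-methoxybenzyl)-3,5-dimethoxyphenol | COc1ccc(Cc2c(O)cc(OC)cc2OC)cc1 | intermediate
15 | 2,4-dibromo-3,5-dimethoxy-6-(4-methoxybenzyl)phenol | COc1ccc(Cc2c(O)c(Br)c(OC)c(Br)c2OC)cc1 | intermediate
16 | 2,4-dibromo-3,5-dimethoxy-6-(4-methoxybenzyl)phenyl 2-[5,6,7,8-tetramethoxy-4-(4-methoxyphenyl)-2-oxo-2H-chromen-3-yl]acetate | O=C(Cc1c(-c2ccc(OC)cc2)c2c(OC)c(OC)c(OC)c(OC)c2oc1=O)Oc1c(Br)c(OC)c(Br)c(OC)c1Cc1ccc(OC)cc1 | intermediate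
17 | 2,4-dibromo-3,5-dimethoxy-6-(4-methoxybenzyl)phenyl 2-diazo-2-[5,6,7,8-tetramethoxy-4-(4-methoxyphenyl)-2-oxo-2H-chromen-3-yl]acetate | [N-]=[N+]=C(C(=O)Oc1c(Br)c(OC)c(Br)c(OC)c1Cc1ccc(OC)cc1)c1c(-c2ccc(OC)cc2)c2c(OC)c(OC)c(OC)c(OC)c2oc1=O | intermediate
18 | (3S,4R)-6,8-dibromo-5,7-dimethoxy-4-(4-methoxyphenyl)-3-[5,6,7,8-tetramethoxy-4-(4-methoxyphenyl)-2-oxo-2H-chromen-3-yl]chroman-2-one, 3,4-cis | O=C1Oc2c(Br)c(OC)c(Br)c(OC)c2[C@@H](c2ccc(OC)cc2)[C@H]1c1c(-c2ccc(OC)cc2)c2c(OC)c(OC)c(OC)c(OC)c2oc1=O | intermediate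
19 | (3R,4R)-6,8-dibromo-5,7-dimethoxy-4-(4-methoxyphenyl)-3-[5,6,7,8-tetramethoxy-4-(4-methoxyphenyl)-2-oxo-2H-chromen-3-yl]chroman-2-one, 3,4-trans | O=C1Oc2c(Br)c(OC)c(Br)c(OC)c2[C@@H](c2ccc(OC)cc2)[C@@H]1c1c(-c2ccc(OC)cc2)c2c(OC)c(OC)c(OC)c(OC)c2oc1=O | intermediate
20 | (3R,4R)-5,7-dimethoxy-4-(4-methoxyphenyl)-3-[5,6,7,8-tetramethoxy-4-(4-methoxyphenyl)-2-oxo-2H-chromen-3-yl]chroman-2-one, 3,4-trans | O=C1Oc2cc(OC)cc(OC)c2[C@@H](c2ccc(OC)cc2)[C@@H]1c1c(-c2ccc(OC)cc2)c2c(OC)c(OC)c(OC)c(OC)c2oc1=O | intermediate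
21 | (3R,4R)-5,7-dimethoxy-4-(4-methoxyphenyl)-3-[(3S,4R)-5,6,7,8-tetramethoxy-4-(4-methoxyphenyl)-2-oxochroman-3-yl]chroman-2-one, 3,4-trans and 3′,4′-cis | O=C1Oc2cc(OC)cc(OC)c2[C@@H](c2ccc(OC)cc2)[C@@H]1[C@H]1C(=O)Oc2c(OC)c(OC)c(OC)c(OC)c2[C@H]1c1ccc(OC)cc1 | intermediate
22 | dilithium bis-enolate of 21 (C3 and C3′ trigonal, C4 and C4′ as in 21) | [Li+].[Li+].[O-]C1Oc2cc(OC)cc(OC)c2[C@@H](c2ccc(OC)cc2)C=1C1=C([O-])Oc2c(OC)c(OC)c(OC)c(OC)c2[C@H]1c1ccc(OC)cc1 | intermediate
23 | (3S,4R)-5,7-dimethoxy-4-(4-methoxyphenyl)-3-[(3S,4R)-5,6,7,8-tetramethoxy-4-(4-methoxyphenyl)-2-oxochroman-3-yl]chroman-2-one, cis in both lactones | O=C1Oc2cc(OC)cc(OC)c2[C@@H](c2ccc(OC)cc2)[C@H]1[C@H]1C(=O)Oc2c(OC)c(OC)c(OC)c(OC)c2[C@H]1c1ccc(OC)cc1 | intermediate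
24 | (3S,4R)-5,7-dihydroxy-4-(4-hydroxyphenyl)-3-[(3S,4R)-5,6,7,8-tetrahydroxy-4-(4-hydroxyphenyl)-2-oxochroman-3-yl]chroman-2-one | O=C1Oc2cc(O)cc(O)c2[C@@H](c2ccc(O)cc2)[C@H]1[C@H]1C(=O)Oc2c(O)c(O)c(O)c(O)c2[C@H]1c1ccc(O)cc1 | target

Total step count: 12. Longest linear sequence: 10 steps (steps 1, 2, 3, 4, 7, 8, 9, 10, 11, 12, from 1,2,3,4-tetramethoxybenzene).

Steps most likely to fail

Step 9. The carbene may be consumed before it reaches C4–H, because the ester must first turn into its less favoured s-cis rotamer; electrophilic attack on an arene, dimerisation or poor discrimination between the two enantiotopic hydrogens would follow. The fallback makes the same C3–C4 bond by a known conjugate addition. It sets out from acid 10 and benzhydrol 13, here isolated after the Grignard addition of step 5. Compound 13 is converted with sodium 4-methylbenzenesulfinate and acid into the sulfone 2-[(4-methoxyphenyl)(4-methylbenzenesulfonyl)methyl]-3,5-dimethoxyphenol F1. With base, F1 releases in situ the ortho-quinone methide 6-[(4-methoxyphenyl)methylidene]-3,5-dimethoxycyclohexa-2,4-dien-1-one F2. Acid 10 is activated with pivaloyl chloride and i-Pr2NEt as the mixed anhydride 2,2-dimethylpropanoic 2-[5,6,7,8-tetramethoxy-4-(4-methoxyphenyl)-2-oxo-2H-chromen-3-yl]acetic anhydride F3. Under a chiral isothiourea Lewis base (benzotetramisole) the derived C1-ammonium enolate adds to F2 and the phenoxide lactonises, a known formal [4+2] annulation in which the catalyst sets C4. Equilibration of C3 with DBU gives the trans lactone 20, and the route is rejoined there with the hydrogenation of step 10 (no bromine to remove, no amine needed).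

Step 10. Facial selectivity in the hydrogenation of the tetrasubstituted coumarin may be weak or opposite to the conformational model, or the alkene may resist reduction.

Step 11. The lactone enolates may fragment by ring opening to ketenes, the second deprotonation may stay incomplete, or protonation may drift to thermodynamic control during the quench. The fallback avoids strong base. It sets out from 21, which is enolised softly (Me3SiOSO2CF3, Et3N, CH2Cl2) to the bis(trimethylsilyl ketene acetal) of 21 F4. F4 is protodesilylated at low temperature with a bulky Brønsted acid (a 2,6-disubstituted phenol activated by SnCl4), each ketene acetal being protonated anti to its neighbouring aryl group. The route is rejoined at 23.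

Further compounds
F1 | step 9 | 2-[(4-methoxyphenyl)(4-methylbenzenesulfonyl)methyl]-3,5-dimethoxyphenol (racemic) | COc1ccc(cc1)C(c1c(O)cc(OC)cc1OC)S(=O)(=O)c1ccc(C)cc1
F2 | step 9 | 6-[(4-methoxyphenyl)methylidene]-3,5-dimethoxycyclohexa-2,4-dien-1-one | COC1=CC(=O)C(=Cc2ccc(OC)cc2)C(OC)=C1
F3 | step 9 | 2,2-dimethylpropanoic 2-[5,6,7,8-tetramethoxy-4-(4-methoxyphenyl)-2-oxo-2H-chromen-3-yl]acetic anhydride | CC(C)(C)C(=O)OC(=O)Cc1c(-c2ccc(OC)cc2)c2c(OC)c(OC)c(OC)c(OC)c2oc1=O
F4 | step 11 | bis(trimethylsilyl ketene acetal) of 21 (C3 and C3′ trigonal, C4 and C4′ as in 21) | C[Si](C)(C)OC1Oc2cc(OC)cc(OC)c2[C@@H](c2ccc(OC)cc2)C=1C1=C(O[Si](C)(C)C)Oc2c(OC)c(OC)c(OC)c(OC)c2[C@H]1c1ccc(OC)cc1
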